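The arene of the chromene attached to alkene carbon C1 (ring A) has oxygen on C5, C7 and C8a and carbon C1 on C8. With C1 as a carbonyl, this 1,3,5-trioxygenated, C-acylated ring is what a folded poly-β-carbonyl chain delivers, so the route disconnects the C8–C8a bond. In one operation a stable pyranone is opened to the true precursor, a methyl 3-methoxy-5,7-dioxodec-2-enoate that already carries the (S)-centre and chromene B, and its C6 closes onto the ester carbon to form the ring-A arene. The C3 enol ether shuts off the competing aldol mode and ends as the 5-methoxy group.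

Key step: step 6

Assumption: chain atoms are numbered as in the dec-2-enoate (ester carbon C1, stereocentre C9), and the (R)-prolinol catalyst is taken to follow its usual shielding model; its enantiomer is equally available should the sense prove opposite.

Step 1
Reactants: 1 3,5-dimethoxyphenol; 2 (E)-but-2-enal
Product: 4 (4S)-5,7-dimethoxy-4-methylchroman-2-ol (both C2 epimers), via hydroxy aldehyde 3 (not isolated)
Conditions: (R)-α,α-diphenylprolinol trimethylsilyl ether (20 mol %), PhCO2H (20 mol %), toluene, 0 °C
Reagents that add atoms: none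
Why: Iminium-ion-catalysed Friedel–Crafts alkylation of the electron-rich phenol through its ortho carbon followed by hemiacetal closure, in which the diphenyl(silyloxy)methyl group of the catalyst shields one face of the E-iminium ion of 2 so that the aryl carbon should add to the open face and set the (S)-centre.

Step 2
Reactants: 4 (4S)-5,7-dimethoxy-4-methylchroman-2-ol
Product: 5 (S)-5,7-dimethoxy-4-methylchroman-2-one
Conditions: pyridinium chlorochromate [C5H5NH][CrO3Cl], 4 Å MS, CH2Cl2, rt; recrystallisation
Reagents that add atoms: none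
Why: Oxidation of a lactol to the lactone with hexavalent chromium leaves the benzylic stereocentre untouched, and the lactone should be crystalline so that its enantiomeric purity can be raised by recrystallisation.

Step 3
Reactants: 5 (S)-5,7-dimethoxy-4-methylchroman-2-one
Product: 6 (S)-3-(2-hydroxy-4,6-dimethoxyphenyl)-N-methoxy-N-methylbutanamide
Conditions: MeNHOMe·HCl, AlMe3, CH2Cl2, 0 °C to rt; then cold 0.5 M HCl
Reagents that add atoms: N,O-dimethylhydroxylamine hydrochloride, CNOC.Cl
Why: Aminolysis of the aryl ester (lactone) by the aluminium amide gives the N-methoxy-N-methylamide (Weinreb amide), which frees the phenol and should close back to the lactone far less readily than an ester would.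

Step 4
Reactants: 6 (S)-3-(2-hydroxy-4,6-dimethoxyphenyl)-N-methoxy-N-methylbutanamide; 7 3-methylbut-2-enal
Product: 9 (S)-3-(5,7-dimethoxy-2,2-dimethyl-2H-chromen-8-yl)-N-methoxy-N-methylbutanamide, via ortho-quinone methide 8 (not isolated)
Conditions: ethylenediammonium diacetate (20 mol %), xylene, 130 °C
Reagents that add atoms: none
Why: Amine-salt-catalysed Knoevenagel-type condensation of the phenol through its only free ortho carbon with 7 gives 8, whose oxa-6π electrocyclisation closes the 2,2-dimethylpyran ring of chromene B with a single possible regiochemistry.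

Step 5
Reactants: 9 (S)-3-(5,7-dimethoxy-2,2-dimethyl-2H-chromen-8-yl)-N-methoxy-N-methylbutanamide; 10 4-methoxy-6-methyl-2H-pyran-2-one
Product: 12 6-[(4S)-4-(5,7-dimethoxy-2,2-dimethyl-2H-chromen-8-yl)-2-oxopentyl]-4-methoxy-2H-pyran-2-one, via lithium dienolate 11 (not isolated)
Conditions: 10, LiN(SiMe3)2, THF, −78 °C; then 9, −78 to −30 °C; AcOH
Reagents that add atoms: none
Why: C-Acylation of the vinylogous ester enolate of 10 (deprotonated at the 6-methyl group) by the Weinreb amide stops at the ketone stage, forms the future C6–C7 bond and leaves the non-enolisable stereocentre alone.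

Step 6
Reactants: 12 6-[(4S)-4-(5,7-dimethoxy-2,2-dimethyl-2H-chromen-8-yl)-2-oxopentyl]-4-methoxy-2H-pyran-2-one
Product: 14 (S)-1-(2,6-dihydroxy-4-methoxyphenyl)-3-(5,7-dimethoxy-2,2-dimethyl-2H-chromen-8-yl)butan-1-one, via open-chain ester 13 (not isolated)
Conditions: Mg(OMe)2, MeOH, reflux; then cold dil. HCl
Reagents that add atoms: magnesium methoxide, [Mg+2].[O-]C.[O-]C (source of the ester methoxy group of 13)
Why: Magnesium-bound methoxide adds to the lactone carbonyl of 12 and opens the pyranone to ester 13, held as the magnesium chelate of its 5,7-diketone, whose C6 carbanion attacks the ester carbon C1 in a Claisen (Dieckmann-type) condensation, after which loss of methoxide and enolisation give the arene. The closest known reactions are the base-mediated Claisen cyclisation of 3,5,7-triketo esters to acylphloroglucinols and the Mg(OMe)2-induced conversion of 6-(2-oxoalkyl)-4-methoxypyran-2-ones into 2-acyl-5-methoxyresorcinols. Ring A closes in the 6-exo-trig mode by forming the bond that becomes C8–C8a of chromene A (the two ortho carbons are still equivalent at this stage). No stereocentre is created, and the existing one at C9 is not at an enolisable position. The step needs C-acylation through C6 to win over aldol closure from C2 onto the C7 ketone and over closures through oxygen; the C3 methyl enol ether makes C2 a non-nucleophilic vinyl carbon, its (E) geometry inherited from the ring holds the ester beside C6, and C6 is the only doubly activated carbon.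

Step 7
Reactants: 14 (S)-1-(2,6-dihydroxy-4-methoxyphenyl)-3-(5,7-dimethoxy-2,2-dimethyl-2H-chromen-8-yl)butan-1-one; 7 3-methylbut-2-enal
Product: 16 (S)-3-(5,7-dimethoxy-2,2-dimethyl-2H-chromen-8-yl)-1-(7-hydroxy-5-methoxy-2,2-dimethyl-2H-chromen-8-yl)butan-1-one, via ortho-quinone methide 15 (not isolated)
Conditions: 7 (1.2 equiv), ethylenediammonium diacetate (20 mol %), toluene, 110 °C
Reagents that add atoms: none
Why: The same Knoevenagel-type condensation and oxa-6π electrocyclisation as in step 4 applies, and because the two hydroxyl groups of 14 are equivalent and each free ring carbon has only one hydroxyl neighbour, 15 can close only to the 8-acyl-7-hydroxy-5-methoxychromene.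

Step 8
Reactants: 16 (S)-3-(5,7-dimethoxy-2,2-dimethyl-2H-chromen-8-yl)-1-(7-hydroxy-5-methoxy-2,2-dimethyl-2H-chromen-8-yl)butan-1-one
Product: 17 (S)-1,3-bis(5,7-dimethoxy-2,2-dimethyl-2H-chromen-8-yl)butan-1-one
Conditions: MeI, K2CO3, DMF, 50 °C
Reagents that add atoms: iodomethane, CI
Why: Williamson O-methylation of the remaining hydrogen-bonded phenol under carbonate conditions, which are too weak to enolise the ketone.

Step 9
Reactants: 17 (S)-1,3-bis(5,7-dimethoxy-2,2-dimethyl-2H-chromen-8-yl)butan-1-one
Product: 18 (3S)-1,3-bis(5,7-dimethoxy-2,2-dimethyl-2H-chromen-8-yl)butan-1-ol (both C1 epimers)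
Conditions: LiAlH4, THF, 0 °C; NaOH work-up
Reagents that add atoms: none
Why: Hydride reduction of the hindered aryl ketone gives the benzylic alcohol without control at C1, which does not matter because C1 becomes an alkene carbon in the next step.

Step 10
Reactants: 18 (3S)-1,3-bis(5,7-dimethoxy-2,2-dimethyl-2H-chromen-8-yl)butan-1-ol
Product: 19 8-[(1E,3S)-3-(5,7-dimethoxy-2,2-dimethyl-2H-chromen-8-yl)but-1-en-1-yl]-5,7-dimethoxy-2,2-dimethyl-2H-chromene
Conditions: pyridinium p-toluenesulfonate (10 mol %), toluene, 60 °C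
Reagents that add atoms: none
Why: Mild acid-catalysed E1 dehydration runs through a benzylic cation stabilised by the three oxygen substituents of ring A, and loss of a C2 proton should give the more stable conjugated (E)-alkene without involving the C3 centre.

Compound list
1 | 3,5-dimethoxyphenol | COc1cc(O)cc(OC)c1 | starting material
2 | (E)-but-2-enal | C/C=C/C=O | starting material
3 | (S)-3-(2-hydroxy-4,6-dimethoxyphenyl)butanal | O=CC[C@H](C)c1c(O)cc(OC)cc1OC | intermediate
4 | (4S)-5,7-dimethoxy-4-methylchroman-2-ol (both C2 epimers) | OC1C[C@H](C)c2c(OC)cc(OC)cc2O1 | intermediate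
5 | (S)-5,7-dimethoxy-4-methylchroman-2-one | O=C1C[C@H](C)c2c(OC)cc(OC)cc2O1 | intermediate
6 | (S)-3-(2-hydroxy-4,6-dimethoxyphenyl)-N-methoxy-N-methylbutanamide | CON(C)C(=O)C[C@H](C)c1c(O)cc(OC)cc1OC | intermediate
7 | 3-methylbut-2-enal | CC(C)=CC=O | starting material
8 | (S)-3-[2,4-dimethoxy-5-(3-methylbut-2-en-1-ylidene)-6-oxocyclohexa-1,3-dien-1-yl]-N-methoxy-N-methylbutanamide (ortho-quinone methide) | CON(C)C(=O)C[C@H](C)C1=C(OC)C=C(OC)C(=CC=C(C)C)C1=O | intermediate
9 | (S)-3-(5,7-dimethoxy-2,2-dimethyl-2H-chromen-8-yl)-N-methoxy-N-methylbutanamide | CON(C)C(=O)C[C@H](C)c1c(OC)cc(OC)c2c1OC(C)(C)C=C2 | intermediate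
10 | 4-methoxy-6-methyl-2H-pyran-2-one | COC1=CC(=O)OC(C)=C1 | starting material
11 | (4-methoxy-2-oxo-2H-pyran-6-yl)methyllithium (lithium dienolate of 10) | [Li]CC1=CC(OC)=CC(=O)O1 | intermediate
12 | 6-[(4S)-4-(5,7-dimethoxy-2,2-dimethyl-2H-chromen-8-yl)-2-oxopentyl]-4-methoxy-2H-pyran-2-one | COC1=CC(=O)OC(CC(=O)C[C@H](C)c2c(OC)cc(OC)c3c2OC(C)(C)C=C3)=C1 | intermediate
13 | methyl (2E,9S)-9-(5,7-dimethoxy-2,2-dimethyl-2H-chromen-8-yl)-3-methoxy-5,7-dioxodec-2-enoate (precursor of the key step, formed in the flask) | COC(=O)/C=C(/OC)CC(=O)CC(=O)C[C@H](C)c1c(OC)cc(OC)c2c1OC(C)(C)C=C2 | intermediate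
14 | (S)-1-(2,6-dihydroxy-4-methoxyphenyl)-3-(5,7-dimethoxy-2,2-dimethyl-2H-chromen-8-yl)butan-1-one | COc1cc(O)c(C(=O)C[C@H](C)c2c(OC)cc(OC)c3c2OC(C)(C)C=C3)c(O)c1 | intermediate
15 | (S)-3-(5,7-dimethoxy-2,2-dimethyl-2H-chromen-8-yl)-1-[2-hydroxy-4-methoxy-5-(3-methylbut-2-en-1-ylidene)-6-oxocyclohexa-1,3-dien-1-yl]butan-1-one (ortho-quinone methide) | COC1=CC(O)=C(C(=O)C[C@H](C)c2c(OC)cc(OC)c3c2OC(C)(C)C=C3)C(=O)C1=CC=C(C)C | intermediate
16 | (S)-3-(5,7-dimethoxy-2,2-dimethyl-2H-chromen-8-yl)-1-(7-hydroxy-5-methoxy-2,2-dimethyl-2H-chromen-8-yl)butan-1-one | COc1cc(O)c(C(=O)C[C@H](C)c2c(OC)cc(OC)c3c2OC(C)(C)C=C3)c2c1C=CC(C)(C)O2 | intermediate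
17 | (S)-1,3-bis(5,7-dimethoxy-2,2-dimethyl-2H-chromen-8-yl)butan-1-one | COc1cc(OC)c(C(=O)C[C@H](C)c2c(OC)cc(OC)c3c2OC(C)(C)C=C3)c2c1C=CC(C)(C)O2 | intermediate
18 | (3S)-1,3-bis(5,7-dimethoxy-2,2-dimethyl-2H-chromen-8-yl)butan-1-ol (both C1 epimers) | COc1cc(OC)c(C(O)C[C@H](C)c2c(OC)cc(OC)c3c2OC(C)(C)C=C3)c2c1C=CC(C)(C)O2 | intermediate
19 | 8-[(1E,3S)-3-(5,7-dimethoxy-2,2-dimethyl-2H-chromen-8-yl)but-1-en-1-yl]-5,7-dimethoxy-2,2-dimethyl-2H-chromene | COc1cc(OC)c(/C=C/[C@H](C)c2c(OC)cc(OC)c3c2OC(C)(C)C=C3)c2c1C=CC(C)(C)O2 | target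

Total step count: 10. Longest linear sequence: 10 steps, from 1 to 19.

Steps most likely to fail

Step 6 (key step). Ring opening may stall because the base first removes a proton from the side-chain methylene of 12. Methoxide may also cut the chain between C6 and C7 (retro-Claisen), or the opened chain may close again through oxygen on acidification. The fallback runs from 9 back to 14 and brings ring A in as an intact arene instead of building it. 5-Methoxyresorcinol is protected with chloromethyl methyl ether and i-Pr2NEt to give 1-methoxy-3,5-bis(methoxymethoxy)benzene F1. F1 is lithiated between the two acetal groups (n-BuLi, THF, 0 °C) and acylated with Weinreb amide 9 to give (S)-1-[4-methoxy-2,6-bis(methoxymethoxy)phenyl]-3-(5,7-dimethoxy-2,2-dimethyl-2H-chromen-8-yl)butan-1-one F2. Brief treatment of F2 with dilute HCl in MeOH at 0 °C to rt removes both acetals and gives 14.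

Step 4. At 130 °C the free phenol may close onto the amide carbonyl and return lactone 5 faster than the monophenol condenses with 7. The fallback runs from 6 back to 9 and caps the phenol before any heating. O-Alkylation of 6 with 3-chloro-3-methylbut-1-yne (1,8-diazabicyclo[5.4.0]undec-7-ene, CuCl2 cat., MeCN, 0 °C) gives the aryl propargyl ether (S)-3-[2,4-dimethoxy-6-(2-methylbut-3-yn-2-yloxy)phenyl]-N-methoxy-N-methylbutanamide F3. Heating F3 in xylene at 140 °C (aromatic Claisen rearrangement, 1,5-hydrogen shift, oxa-6π electrocyclisation) gives 9.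

Step 1. Facial control may erode with the small methyl group on the iminium ion, and attack through the para carbon of 1 may compete with the ortho alkylation. The fallback runs from 1 back to 5 and sets the centre by reduction instead of C–C bond formation. Pechmann condensation of 1 with ethyl acetoacetate (H2SO4, 0 °C to rt) gives 5,7-dimethoxy-4-methyl-2H-chromen-2-one F4. Asymmetric conjugate reduction of F4 with a copper hydride catalyst made from Cu(OAc)2, the bisphosphine DTBM-SEGPHOS (the enantiomer that leads to the (S)-lactone), (EtO)2MeSiH and t-BuOH in toluene gives 5, which is recrystallised as in the main route.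

Further compounds
F1 | step 6 | 1-methoxy-3,5-bis(methoxymethoxy)benzene | COCOc1cc(OC)cc(OCOC)c1
F2 | step 6 | (S)-1-[4-methoxy-2,6-bis(methoxymethoxy)phenyl]-3-(5,7-dimethoxy-2,2-dimethyl-2H-chromen-8-yl)butan-1-one | COCOc1cc(OC)cc(OCOC)c1C(=O)C[C@H](C)c1c(OC)cc(OC)c2c1OC(C)(C)C=C2
F3 | step 4 | (S)-3-[2,4-dimethoxy-6-(2-methylbut-3-yn-2-yloxy)phenyl]-N-methoxy-N-methylbutanamide | CON(C)C(=O)C[C@H](C)c1c(OC(C)(C)C#C)cc(OC)cc1OC
F4 | step 1 | 5,7-dimethoxy-4-methyl-2H-chromen-2-one | Cc1cc(=O)oc2cc(OC)cc(OC)c12
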